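## Retrosynthetic overview

1. The target is a deoxybenzoin. The last disconnection is the bond between the ketone α-carbon (CH2) and C1 of the 4-methoxyphenyl ring. It is made by Pd-catalysed enolate arylation of a C16 6-acetyl-2H-chromene with 4-bromoanisole (C7), and the 7-OH is released in the same flask.
2. Enabling feature: the C=O on C6 of the benzene ring of the benzopyran is flanked by C5–OMe and C7–O. The acetyl CH3 is therefore the only carbon with α-hydrogens, which gives one possible enolate at a twisted, shielded carbonyl. The pyran C3=C4 bond next to quaternary C2 is a poor partner for arylpalladium.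
3. The 5-OMe/7-OH pattern comes from a placeholder. MOM on one of the two equivalent ortho hydroxyls of a phloroacetophenone 4-O-(1,1-dimethylpropargyl) ether leaves the other OH chelated. That OH steers the Claisen/oxa-6π cascade to its own side and is methylated afterwards.
4. Ring order: the benzene ring of the chromene is bought (phloroacetophenone), the pyran ring is closed in step 3, and the anisyl ring is bought and attached in step 5.

Key step: step 5

Remark on the chemistry: the target has no stereocentre, and its only non-aromatic C=C is the ring-constrained cis C3=C4 bond of the pyran, so no stereodescriptor is needed. Phloroacetophenone is used in dried (anhydrous) form.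

## Route

Step 1
Reactants: 1 phloroacetophenone [1-(2,4,6-trihydroxyphenyl)ethanone]; 2 3-chloro-3-methylbut-1-yne
Product: 3 aryl propargyl ether 1-[2,6-dihydroxy-4-(2-methylbut-3-yn-2-yloxy)phenyl]ethanone
Conditions: K2CO3 (1.1 equiv), KI (cat.), CuI (cat.), acetone, 50 °C, Ar
Reagents that add atoms: none
Why: Copper-assisted Williamson-type O-propargylation: the 4-OH is the most acidic and least hindered hydroxyl and the only one that cannot hydrogen-bond to the acetyl C=O, so one equivalent of base should direct the bulky tertiary electrophile to this oxygen alone.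

Step 2
Reactants: 3 aryl propargyl ether
Product: 4 mono-MOM ether 1-[2-hydroxy-6-(methoxymethoxy)-4-(2-methylbut-3-yn-2-yloxy)phenyl]ethanone
Conditions: MOMCl (1.05 equiv), K2CO3 (1.2 equiv), acetone, 0 °C to rt
Reagents that add atoms: chloromethyl methyl ether (MOMCl), COCCl
Why: Chelation-controlled Williamson-type mono-protection (MOM ether formation): the two ortho hydroxyls are equivalent and only one at a time can bind the C=O, so the first alkylation is easy, whereas the remaining OH is then locked in a six-membered hydrogen-bonded chelate and should stay free.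

Step 3
Reactants: 4 mono-MOM ether
Product: 7 chromene 1-[5-hydroxy-7-(methoxymethoxy)-2,2-dimethyl-2H-chromen-6-yl]ethanone, via allenylphenol 5 (not isolated), via ortho-quinone methide 6 (not isolated)
Conditions: o-xylene, 140 °C, Ar
Reagents that add atoms: none
Why: Aromatic propargyl Claisen rearrangement followed by enolisation, [1,5]-H shift and oxa-6π electrocyclisation: as in ethers of 2,4-dihydroxyacetophenone, the hydrogen-bonded chelate ring fixes the bonds of the arene so that the [3,3] shift should go to the carbon next to the chelated OH, and only the non-chelated hydroxyl of 5 passes on its proton and closes the pyran ring, giving the linear 6-acetyl isomer.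

Step 4
Reactants: 7 chromene
Product: 8 methyl ether 1-[5-methoxy-7-(methoxymethoxy)-2,2-dimethyl-2H-chromen-6-yl]ethanone
Conditions: MeI (3 equiv), K2CO3 (3 equiv), DMF, 45 °C
Reagents that add atoms: iodomethane (MeI), CI
Why: Williamson O-methylation of the only free phenol: the chelated and flanked 5-OH needs excess MeI and a polar solvent, but carbonate is too weak to enolise the ketone, and the MOM ether and the chromene are inert to these conditions.

Step 5
Reactants: 8 methyl ether; 9 4-bromoanisole
Product: 11 target 1-(7-hydroxy-5-methoxy-2,2-dimethyl-2H-chromen-6-yl)-2-(4-methoxyphenyl)ethanone, via MOM-protected deoxybenzoin 10 (not isolated)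
Conditions: Pd2(dba)3 (1.5 mol %), Xantphos (3.6 mol %), NaOt-Bu (2.2 equiv), 1,4-dioxane, 80 °C; then 3 M aq HCl, MeOH, 45 °C, same flask
Reagents that add atoms: none
Why: Buchwald–Hartwig–Miura α-arylation of a ketone: Pd(0)/Xantphos inserts into the C–Br bond of 9, the sodium enolate of 8 displaces bromide on palladium, and C–C reductive elimination from the arylpalladium enolate forms the CH2–aryl bond of 10, which the second equivalent of base stores as its more stabilised enolate. The closest known reaction type is the monoarylation of aryl methyl ketones, including 2,6-disubstituted ones, with electron-rich aryl bromides under wide-bite-angle or bulky phosphine catalysis. No ring is closed and no stereocentre is formed in this step. Three selectivities are needed: site (secured because the CH3 of the C6 acetyl group is the only enolisable carbon), mono- over diarylation (secured by the chelating ligand, by the deprotonated state of 10 and by the crowding from 5-OMe and 7-OMOM), and enolate coupling over Heck insertion (secured because the pyran C3=C4 bond is cis-disubstituted and adjoins quaternary C2). The MOM ether keeps the 7-oxygen neutral, since a free phenoxide would turn the ketone into a vinylogous carboxylate that is hard to enolise and could chelate palladium. Acidification with HCl in methanol then protonates the enolate and transacetalises the MOM group, the most labile acetal because the liberated 7-OH hydrogen-bonds to the C=O, so that one operation completes the C21 skeleton and delivers 11.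

## Compound list

1 | phloroacetophenone, 1-(2,4,6-trihydroxyphenyl)ethanone | CC(=O)c1c(O)cc(O)cc1O | starting material
2 | 3-chloro-3-methylbut-1-yne | C#CC(C)(C)Cl | starting material
3 | 1-[2,6-dihydroxy-4-(2-methylbut-3-yn-2-yloxy)phenyl]ethanone | CC(=O)c1c(O)cc(OC(C)(C)C#C)cc1O | intermediate
4 | 1-[2-hydroxy-6-(methoxymethoxy)-4-(2-methylbut-3-yn-2-yloxy)phenyl]ethanone | CC(=O)c1c(O)cc(OC(C)(C)C#C)cc1OCOC | intermediate
5 | allenylphenol, 1-[2,4-dihydroxy-6-(methoxymethoxy)-3-(3-methylbuta-1,2-dienyl)phenyl]ethanone | CC(=O)c1c(O)c(C=C=C(C)C)c(O)cc1OCOC | intermediate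
6 | ortho-quinone methide, (6Z)-4-acetyl-5-hydroxy-3-(methoxymethoxy)-6-(3-methylbut-2-enylidene)cyclohexa-2,4-dien-1-one | CC(C)=C/C=C1\C(=O)C=C(OCOC)C(C(C)=O)=C1O | intermediate
7 | 1-[5-hydroxy-7-(methoxymethoxy)-2,2-dimethyl-2H-chromen-6-yl]ethanone | CC(=O)c1c(O)c2C=CC(C)(C)Oc2cc1OCOC | intermediate
8 | 1-[5-methoxy-7-(methoxymethoxy)-2,2-dimethyl-2H-chromen-6-yl]ethanone | CC(=O)c1c(OC)c2C=CC(C)(C)Oc2cc1OCOC | intermediate
9 | 4-bromoanisole | COc1ccc(Br)cc1 | starting material
10 | 1-[5-methoxy-7-(methoxymethoxy)-2,2-dimethyl-2H-chromen-6-yl]-2-(4-methoxyphenyl)ethanone | COc1ccc(CC(=O)c2c(OC)c3C=CC(C)(C)Oc3cc2OCOC)cc1 | intermediate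
11 | 1-(7-hydroxy-5-methoxy-2,2-dimethyl-2H-chromen-6-yl)-2-(4-methoxyphenyl)ethanone | COc1ccc(CC(=O)c2c(O)cc3c(c2OC)C=CC(C)(C)O3)cc1 | target

## Step count and risks

Total steps: 5. Longest linear sequence: 5 (1 → 3 → 4 → 7 → 8 → 11).

**Step 3.**
- Risk: the [3,3] shift may discriminate poorly between the two ortho carbons of 4, and ring closure could engage the wrong hydroxyl.
- Fallback: it sets out from 3 and returns at 7, and replaces electronic site control by symmetry followed by steric differentiation. In 3 both ortho carbons are equivalent. It is heated (o-xylene, 140 °C) before any protection, and the same cascade should give 1-(5,7-dihydroxy-2,2-dimethyl-2H-chromen-6-yl)ethanone F1. One equivalent of MOMCl with K2CO3 should then cap the 7-OH, whose neighbour is C8–H, in preference to the 5-OH, which is buttressed by C4–H. This gives 7.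

**Step 1.**
- Risk: O-alkylation by the tertiary propargylic chloride may lose out to elimination of HCl, to C-alkylation of the phloroglucinol ring or to multiple alkylation.
- Fallback: it sets out from 1 and returns at 7, and avoids the propargyl ether altogether.
  - TBSCl (1 equiv) and imidazole in DMF at 0 °C should silylate the non-chelated 4-OH to give 1-[4-(tert-butyldimethylsilyloxy)-2,6-dihydroxyphenyl]ethanone F2.
  - MOMCl and i-Pr2NEt should give 1-[4-(tert-butyldimethylsilyloxy)-2-hydroxy-6-(methoxymethoxy)phenyl]ethanone F3.
  - TBAF should release 1-[2,4-dihydroxy-6-(methoxymethoxy)phenyl]ethanone F4.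
  - A formal [3+3] chromenylation with 3-methylbut-2-enal (ethylenediammonium diacetate cat., toluene, reflux) then follows. It is a Knoevenagel-type condensation at the carbon between the two free hydroxyls, followed by oxa-6π closure on the non-chelated one, and should give 7.

**Step 5.**
- Risk: the coupling may stall through slow oxidative addition of the electron-rich bromide or sequestration of palladium by the oxygen donors. It may also lose selectivity through a second arylation or insertion into the pyran alkene.
- Fallback: it sets out from 8 and returns at 11. It makes the same bond as an sp2–sp2 Suzuki–Miyaura coupling on a temporary 4-pyranone ring.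
  - HCl in MeOH should give 1-(7-hydroxy-5-methoxy-2,2-dimethyl-2H-chromen-6-yl)ethanone F5.
  - DMF dimethyl acetal at 95 °C should give (E)-3-(dimethylamino)-1-(7-hydroxy-5-methoxy-2,2-dimethyl-2H-chromen-6-yl)prop-2-en-1-one F6.
  - Iodine in CHCl3 at rt should cyclise it to 7-iodo-5-methoxy-2,2-dimethyl-2H,6H-pyrano[3,2-g]chromen-6-one F7.
  - 4-Methoxyphenylboronic acid, Pd(PPh3)4 and Na2CO3 in DME/water should give 5-methoxy-7-(4-methoxyphenyl)-2,2-dimethyl-2H,6H-pyrano[3,2-g]chromen-6-one F8.
  - KOH in aqueous ethanol at reflux should open the pyranone by hydroxide addition and retro-Claisen deformylation to give 11.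

## Further compounds

F1 | step 3 | 1-(5,7-dihydroxy-2,2-dimethyl-2H-chromen-6-yl)ethanone | CC(=O)c1c(O)cc2OC(C)(C)C=Cc2c1O
F2 | step 1 | 1-[4-(tert-butyldimethylsilyloxy)-2,6-dihydroxyphenyl]ethanone | CC(=O)c1c(O)cc(O[Si](C)(C)C(C)(C)C)cc1O
F3 | step 1 | 1-[4-(tert-butyldimethylsilyloxy)-2-hydroxy-6-(methoxymethoxy)phenyl]ethanone | CC(=O)c1c(O)cc(O[Si](C)(C)C(C)(C)C)cc1OCOC
F4 | step 1 | 1-[2,4-dihydroxy-6-(methoxymethoxy)phenyl]ethanone | CC(=O)c1c(O)cc(O)cc1OCOC
F5 | step 5 | 1-(7-hydroxy-5-methoxy-2,2-dimethyl-2H-chromen-6-yl)ethanone | CC(=O)c1c(O)cc2OC(C)(C)C=Cc2c1OC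
F6 | step 5 | (E)-3-(dimethylamino)-1-(7-hydroxy-5-methoxy-2,2-dimethyl-2H-chromen-6-yl)prop-2-en-1-one | CN(C)/C=C/C(=O)c1c(O)cc2OC(C)(C)C=Cc2c1OC
F7 | step 5 | 7-iodo-5-methoxy-2,2-dimethyl-2H,6H-pyrano[3,2-g]chromen-6-one | COc1c2C=CC(C)(C)Oc2cc2occ(I)c(=O)c12
F8 | step 5 | 5-methoxy-7-(4-methoxyphenyl)-2,2-dimethyl-2H,6H-pyrano[3,2-g]chromen-6-one | COc1ccc(cc1)-c1coc2cc3OC(C)(C)C=Cc3c(OC)c2c1=O
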